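The split is the thing to carry.

| setting | summer | midnight | flask |
|---|---|---|---|
| substrate | 0.051 M | 0.051 M | 0.051 M |
| other conformer | 0.25 equiv | 0.38 equiv | 0.500 equiv |
| free catalyst | 17 mol% | 17 mol% | 17 mol% |
| remark | run made earlier | run made earlier |  |
| time |  |  | 10 h |

- summer (time / h: target / %, isomer of the product / %): 1.50: 7, 5; 3.00: 9, 8; 5.00: 13, 14; 6.00: 14, 17
- midnight (time / h: target / %, isomer of the product / %): 0.833: 5, 7; 2.00: 9, 13; 4.00: 11, 16; 6.00: 13, 16

(readings scatter by 1.5 percentage points)

- ratio of target to isomer of the product at 8.0 min
- ratio of target to isomer of the product at 1.0 h
- ratio of target to isomer of the product at 10 h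

- I supposed that the same free catalyst makes target from substrate and isomer of the product from other conformer, so that the two are formed in the ratio of a fixed number times [substrate]/[other conformer], counted on the fractions left and not on the fractions charged.
- The first setting was the equivalents of other conformer: by hand, going from 0.25 equiv in the summer run to 0.38 equiv in the midnight run should divide the early ratio by 1.52, and the first readings, taken at 1.50 h in the summer run and at 0.833 h in the midnight run, fell from 1.40 to 0.714, a factor of 1.96, which is a rough match with a scatter of 1.5 percentage points on readings of 5 %, though the times of the two readings differ as well as the equivalents.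
- Multiplying each first ratio by its equivalents gave 0.350 for the summer run and 0.271 for the midnight run, and I called their mean, 0.311, the split, the early ratio of target to isomer of the product times the equivalents of other conformer, a selectivity factor; for the flask, at 0.500 equiv, it gave me 0.621 at 8.0 min and at 1.0 h.
- The second setting was time: by hand, the summer run charged 20.0 % of its material as other conformer and read 17 % isomer of the product at 6.00 h, which should leave 3 points and a crawl, yet the isomer rose by 3 points in its last hour, so, with a scatter of 1.5 points on each of those two readings, I tentatively read the other conformer in that run as refilled from substrate.
- The ratio in the summer run fell to 0.824 at 6.00 h, and with substrate falling against a refilled other conformer I expected the flask at 10 h to lie below its early value, though I put no number on it.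
- The forecast, which began from “The isomer seems to come mainly from the other conformer”, gave 0.4 at 8.0 min, lower than my early value, then 0.42 at 1.0 h, and a rise to 0.8 at 10 h, where I expected a fall.
- The flask gave 0.600 at 8.0 min, 0.603 at 1.0 h and 0.535 at 10 h.

    free catalyst → spent catalyst C (k = 0.119 /h)
    free catalyst + other conformer → free catalyst + isomer of the product (k = 35.1 /M/h)
    substrate + free catalyst → free catalyst + target (k = 10.5 /M/h)
    free catalyst + target → spent catalyst B (k = 0.779 /M/h)
    2 free catalyst → spent catalyst A (k = 21.1 /M/h)
    substrate ⇌ other conformer (K = 1.30, k = 0.0864 /h)

- At 10.0 h the flask held 32.4 % substrate against 27.1 % other conformer, so the split put the ratio of what was then being formed at 0.371, lower than the 0.535 accumulated by then. On the neighbouring flask with 1.20 equiv of other conformer, the split gave 0.259 for the early time, and that flask gave 0.252 at 8.0 min.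

(The runs were computed for an exercise.)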